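# The target by squarate ring expansion: synthesis design

## The problem

The target (19) is a 1,4-benzoquinone in which C1 and C4 are the carbonyl carbons, C2 carries a methoxy group, C6 carries the fifteen-carbon chain C1'–C15', and C3 and C5 are unsubstituted. Methoxy group and chain flank the same carbonyl, C1, so three ring oxygens (C1, C2, C4) and one carbon substituent (C6) must be placed in exactly this relationship, either through the connectivity of a ring-forming step or through a late, site-selective oxidation of an arene. The only stereocentre is C2' (R), an acetoxy-bearing carbon between the methylene groups C1' and C3'. Nothing else in the molecule can control it, and because no diastereomers can arise a shortfall in enantiomeric purity cannot be repaired later, so it has to enter with full fidelity at the start. The methoxyquinone is a vinylogous ester and a Michael acceptor that amines, hydroxide, hydride and organometallic reagents attack, so all carbanion chemistry must be finished before the quinone is unveiled. The C2' acetate is cleaved by base and lies β to the C1' methylene that the quinone acidifies, so it can also be lost by elimination, and it is best introduced last and without base. What makes a short synthesis possible is that C1 to C4 carry O, OMe, H and O in the order found in a squarate-derived 4-hydroxy-3-methoxycyclobutenone, while C5 and C6 are the two carbons of a 1,1-disubstituted alkene bearing the chain, so the four-membered ring and the alkene can merge into the six-membered ring with ring bond C4–C5 as the only new skeletal bond.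

## Retrosynthesis

**End game (19 ⇒ 18 ⇒ 17 ⇒ 16).** The acyl C–O bond at C2' is cut first, giving hydroxy quinone 18. Behind 18 stands silyl ether 17, and behind 17 the hydroquinone 16. None of these changes touches the skeleton. Acetylating at the hydroquinone stage is rejected because the two phenols of 16 would compete with the carbinol. The forward steps need a neutral oxidant, an acidic fluoride source and a base-free acylation.

**Key cut (16 ⇒ 13).** Ring bond C4–C5 of 16 is cut. This leads through dienone 15 and dienylketene 14 to cyclobutenone 13, in which C1–C4 of the target are a four-membered ring and C5/C6 an alkene. The neighbouring cuts (C6–C1', or a late oxidation of a bought arene) leave the oxygen pattern to a separate selective step. Here all three oxygens are already in place and the 2-methoxy-6-alkyl relationship follows from connectivity. The aromatic ring is reduced to a squarate-derived ring plus a side-chain alkene. The forward reaction needs ring opening with the hydroxyl turned outward and electrocyclization faster than any capture of the ketene.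

**Fragment union (13 ⇒ 12 + 11).** The bond between the ring carbinol carbon (future C1) and the alkene carbon (future C6) is cut, giving alkenyllithium 12 and 3-methoxycyclobutenedione 11. Adding 12 to dimethyl squarate 9 would be simpler but would leave a second methoxy group at C3. With 11 that position is hydrogen. The forward reaction needs 12 to add to the carbonyl next to the methoxy-bearing carbon and not to the vinylogous ester carbonyl.

**The four-carbon unit (11 ⇒ 9).** One methoxy group of 9 is exchanged for hydrogen by hydride addition to one carbonyl (hemi-reduced 10) and acid-induced transposition with loss of methanol. This keeps the whole oxygenated C1–C4 unit in one commercial compound.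

**The alkenyl donor (12 ⇐ 8 ⇐ 6 ⇐ 5).** Reagent 12 comes from bromoalkene 8 by halogen–lithium exchange. The C–Br and C–H bonds of 8 are cut back to the terminal alkyne of silyl ether 6 (Markovnikov haloboration and protonolysis via alkenylborane 7), and 6 to alkynol 5. The alkyne is preferred to a direct 2-bromoallyl transfer because it lets the stereocentre be bought.

**The stereocentre (5 ⇒ 4 ⇒ 3 ⇒ 1 + 2).** Bonds C6–C1' (acetylide to epoxide 4) and C3'–C4' (Grignard reagent 2 to the epoxide of 1) are cut. The three carbons of (R)-epichlorohydrin 1 become C1', C2' and C3', and the stereocentre is never a reacting atom. A reagent-controlled 2-bromoallylation of a long-chain aldehyde would reach the bromoalkene two steps sooner. It is set aside because the enantiomeric purity of an isolated carbinol made from an unbranched aldehyde would depend entirely on the reagent and could not be upgraded afterwards.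

## Roads not taken

**Alternative 1:** The cut is at the C2'–O bond, but the oxygen is borrowed from the ring: the future C1 oxygen acts as nucleophile and the stereocentre is formed inside a dihydrofuran that the target does not contain.

- Forward key step: a zerovalent palladium complex from Pd2(dba)3 and a chiral trans-1,2-diaminocyclohexane bis(2-diphenylphosphinobenzamide) ligand ionises (2E)-4-(2-hydroxy-3,5-dimethoxyphenyl)but-2-en-1-yl methyl carbonate A1. The phenol oxygen closes onto the inner allyl terminus to give (2S)-2-ethenyl-5,7-dimethoxy-2,3-dihydro-1-benzofuran A2.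
- Completion: the vinyl group is extended to the tridecyl chain (cross-metathesis with a long terminal alkene, then saturation). Oxidation of the para-dioxygenated arene with (NH4)2Ce(NO3)6 then cleaves the aryl–oxygen bond, releasing the C2' hydroxyl with its configuration intact together with the quinone, which is compound 18 of the chosen route.
- Merits: the stereocentre is set catalytically, the arene is bought, the carbinol needs no protecting group, and quinone and alcohol appear in one operation.
- Weak points: the enantioselectivity depends on the diastereomeric π-allyl complexes equilibrating faster than an intrinsically fast five-membered ring closure, and nothing in A1 secures this. The stereocentre is created as an allylic aryl ether, so saturation of the chain must avoid hydrogenolysis of that C–O bond. Eleven chain carbons must still be attached after the key step. A1 itself requires an ortho-selective four-carbon functionalisation of an electron-rich phenol.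
- Comparison: the step counts are close, and Alternative 1 is better in catalyst economy and in avoiding a silyl group. The chosen plan sets against this a stereocentre of assured configuration and purity, and a ring whose oxygen pattern follows from connectivity, not from a late oxidative cleavage.

**Alternative 2:** Both bonds at C1' are cut (C6–C1' and C1'–C2') and the ring is bought as an arene.

- Forward key step: 2-[2-(benzyloxy)-3-methoxyphenyl]-4,4,5,5-tetramethyl-1,3,2-dioxaborolane A3 is homologated in one pot, first with chloromethyllithium (bromochloromethane, n-BuLi; Matteson homologation), then with the lithiated form of tetradecyl N,N-di(propan-2-yl)carbamate A4 (s-BuLi, (−)-sparteine). Two successive 1,2-metallate shifts give 2-{(2R)-1-[2-(benzyloxy)-3-methoxyphenyl]pentadecan-2-yl}-4,4,5,5-tetramethyl-1,3,2-dioxaborolane A5.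
- Completion: stereoretentive oxidation of the C–B bond, acetylation, hydrogenolysis of the benzyl ether, and oxidation of the freed phenol at its open para position ((KSO3)2NO or Co(salen) with O2).
- Merits: this is the most convergent and the shortest road, about six operations against ten. The acetate is installed before any quinone exists, so the delicate hydroxy quinone is never handled. On both counts it is better than the chosen plan.
- Weak points: it needs a stoichiometric chiral diamine and two lithium carbenoids at −78 °C in one pot. Chloromethyllithium can insert twice or not at all, and chain homologues of a C15 lipid would be very hard to remove. The enantiomeric purity is that of the lithiated carbamate, with no later correction. The final phenol oxidation must stop at the para-quinone in the presence of the acetate.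
- Comparison: the chosen plan sets against the shorter sequence ordinary reagents, a bought stereocentre, carbon–carbon bonds formed one at a time through isolable intermediates, and an oxygen pattern fixed in the ring-forming event.

**Alternative 3:** Ring bond C1–C6 is cut, and the arene arises by aldol condensation of a linear polyketide.

- Forward key step: heating 6-[(6R)-6-(tert-butyldimethylsilyloxy)-2,4-dioxononadecyl]-2,2-dimethyl-4H-1,3-dioxin-4-one A6 in methanol releases an acylketene that is trapped as methyl (9R)-9-(tert-butyldimethylsilyloxy)-3,5,7-trioxodocosanoate A7. Cs2CO3 and then HCl make its C2 methylene add to the C7 ketone and aromatise to methyl 2,4-dihydroxy-6-[(2R)-2-(tert-butyldimethylsilyloxy)pentadecyl]benzoate A8.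
- Merits: it is biomimetic, the ring substitution is dictated by the chain, no organolithium or strained ring is involved, and the stereocentre comes from a 3-hydroxyacyl unit accessible by asymmetric hydrogenation of a β-keto ester.
- Weak points: A8 has a carbon substituent where the target has the C1 oxygen and lacks the para oxygen. Ester removal, differentiation of two phenols for a single O-methylation and a late para-oxidation therefore follow, five or six steps after the key step, on top of a multistep assembly of A6. In A7 the silyloxy group is β to the C7 ketone, so carbonate base can eliminate it before the ring closes and destroy the stereocentre.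
- Comparison: Alternative 3 is gentler and more easily scaled, but it is clearly longer and makes the ring at the wrong oxidation pattern. The chosen plan delivers the ring with all three oxygens in place.

Key step: step 7

## Route

Assumption: solutions of 2 and of the ethylenediamine complex of lithium acetylide are taken as commercial reagents, and 13 is carried on as the mixture of its two epimers at the ring carbinol carbon, a centre that step 7 destroys.

Step 1
Reactants: 1 (2R)-2-(chloromethyl)oxirane [(R)-epichlorohydrin]; 2 dodecylmagnesium bromide
Product: 3 (2R)-1-chloropentadecan-2-ol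
Conditions: CuI (10 mol%), THF, −40 → 0 °C; then 1 M HCl
Reagents that add atoms: none
Why: Copper-catalysed Grignard opening of a terminal epoxide at its unsubstituted ring carbon; the chloromethyl carbon is left alone at low temperature and the stereocentre is not a reacting atom, so 3 keeps the R configuration of 1.

Step 2
Reactants: 3 (2R)-1-chloropentadecan-2-ol
Product: 5 (4R)-heptadec-1-yn-4-ol, via (2R)-2-tridecyloxirane 4 (not isolated)
Conditions: LiC≡CH·H2NCH2CH2NH2 (3 equiv), DMSO, 0 °C → rt; then H2O
Reagents that add atoms: lithium acetylide (as its ethylenediamine complex), [Li]C#C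
Why: The first equivalent of acetylide deprotonates the alcohol and the alkoxide closes epoxide 4 by intramolecular Williamson displacement of the primary chloride; further acetylide opens 4 at its CH2 terminus (acetylide–epoxide alkylation), so neither event touches the stereocentre.

Step 3
Reactants: 5 (4R)-heptadec-1-yn-4-ol
Product: 6 tert-butyl[(4R)-heptadec-1-yn-4-yloxy]dimethylsilane
Conditions: TBSCl, imidazole, DMF, rt
Reagents that add atoms: tert-butyldimethylsilyl chloride, CC(C)(C)[Si](C)(C)Cl
Why: Standard imidazole-mediated silylation of a secondary alcohol; the silyl ether tolerates tert-butyllithium at −78 °C and neutral heating and is later removed by acidic fluoride, which a quinone withstands.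

Step 4
Reactants: 6 tert-butyl[(4R)-heptadec-1-yn-4-yloxy]dimethylsilane
Product: 8 {[(4R)-2-bromoheptadec-1-en-4-yl]oxy}(tert-butyl)dimethylsilane, via alkenylborane 7 (not isolated)
Conditions: B-bromo-9-BBN, CH2Cl2, 0 °C; then AcOH, 0 °C → rt
Reagents that add atoms: 9-bromo-9-borabicyclo[3.3.1]nonane, BrB1C2CCCC1CCC2
Why: Haloboration of a terminal alkyne: B–Br adds syn with boron on the terminal carbon and bromine on the internal one, and protonolysis of the alkenyl C–B bond by acetic acid gives the 2-bromo-1-alkene; no stereocentre is formed or touched.

Step 5
Reactants: 9 dimethyl squarate (3,4-dimethoxycyclobut-3-ene-1,2-dione)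
Product: 11 3-methoxycyclobut-3-ene-1,2-dione, via 4-hydroxy-2,3-dimethoxycyclobut-2-en-1-one 10 (not isolated)
Conditions: LiAlH(OtBu)3, THF, −78 → −20 °C; then aq. HCl; crude 10, conc. HCl (cat.), CH2Cl2, rt
Reagents that add atoms: water, O
Why: One of the two equivalent carbonyls takes a single hydride from the hindered aluminate (1,2-reduction) to give 10; acid then ionises the carbinol to a methoxy-stabilised cyclobutenyl cation that is hydrolysed with loss of methanol (allylic transposition of a vinylogous ester), leaving hydrogen where a methoxy group stood.

Step 6
Reactants: 8 {[(4R)-2-bromoheptadec-1-en-4-yl]oxy}(tert-butyl)dimethylsilane; 11 3-methoxycyclobut-3-ene-1,2-dione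
Product: 13 4-[(4R)-4-(tert-butyldimethylsilyloxy)heptadec-1-en-2-yl]-4-hydroxy-3-methoxycyclobut-2-en-1-one (both epimers at the ring carbinol carbon), via alkenyllithium 12 (not isolated)
Conditions: 8, t-BuLi (2 equiv), Et2O, −78 °C; then added to 11, THF, −78 °C; aq. NH4Cl, −78 °C
Reagents that add atoms: none
Why: Bromine–lithium exchange (the second equivalent of tert-butyllithium destroys the tert-butyl bromide formed) gives 12, which has no β leaving group; it adds 1,2 to the carbonyl of 11 attached to the methoxy-bearing carbon because the other carbonyl is deactivated as a vinylogous ester; the new ring carbinol centre forms without control and both epimers are used.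

Step 7
Reactants: 13 4-[(4R)-4-(tert-butyldimethylsilyloxy)heptadec-1-en-2-yl]-4-hydroxy-3-methoxycyclobut-2-en-1-one
Product: 16 2-[(2R)-2-(tert-butyldimethylsilyloxy)pentadecyl]-6-methoxybenzene-1,4-diol, via dienylketene 14 (not isolated), via cyclohexa-2,4-dienone 15 (not isolated)
Conditions: toluene (0.02 M, degassed), 110 °C, Ar
Reagents that add atoms: none
Why: This is the thermal ring expansion of a 4-alkenyl-4-hydroxycyclobutenone (Moore rearrangement), the closest known reaction type being the conversion of squarate-derived 4-alkenyl- and 4-aryl-4-hydroxycyclobutenones into hydroquinones. Conrotatory four-electron opening of the bond between the carbonyl carbon and the carbinol carbon of the four-membered ring gives dienylketene 14. The six-membered ring then closes by thermal disrotatory six-electron electrocyclization, which joins the ketene carbon (future C4) to the alkene CH2 (future C5), and dienone 15 enolises to aromatic 16. No stereocentre is created: the ring carbinol centre of 13 is destroyed, so both epimers converge, and C2' is a spectator. The selectivity needed is torquoselectivity, since the alkenyl group must rotate inward to lie next to the ketene, and the strong preference of the hydroxyl donor for outward rotation secures it. Regiochemistry needs no control, because the carbinol carbon becomes C1 between the methoxy-bearing C2 and the chain-bearing C6 by connectivity. High dilution and exclusion of air are meant to keep the ketene from intermolecular capture and the hydroquinone from premature oxidation, and crude 16 is taken directly into step 8.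

Step 8
Reactants: 16 2-[(2R)-2-(tert-butyldimethylsilyloxy)pentadecyl]-6-methoxybenzene-1,4-diol
Product: 17 2-[(2R)-2-(tert-butyldimethylsilyloxy)pentadecyl]-6-methoxycyclohexa-2,5-diene-1,4-dione
Conditions: Ag2O, Na2SO4, Et2O, rt
Reagents that add atoms: none
Why: Two-electron oxidation of a hydroquinone to the para-quinone by Ag2O under neutral, anhydrous conditions; silyl ether and methoxy group are untouched.

Step 9
Reactants: 17 2-[(2R)-2-(tert-butyldimethylsilyloxy)pentadecyl]-6-methoxycyclohexa-2,5-diene-1,4-dione
Product: 18 2-[(2R)-2-hydroxypentadecyl]-6-methoxycyclohexa-2,5-diene-1,4-dione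
Conditions: HF·pyridine, MeCN, 0 °C → rt
Reagents that add atoms: none
Why: Fluoride-induced cleavage of the Si–O bond in an acidic medium; the protonated pyridine is not nucleophilic toward the quinone, the vinylogous ester is stable to acid of this strength, and the C2'–O bond is not broken.

Step 10
Reactants: 18 2-[(2R)-2-hydroxypentadecyl]-6-methoxycyclohexa-2,5-diene-1,4-dione
Product: 19 (2R)-1-(5-methoxy-3,6-dioxocyclohexa-1,4-dien-1-yl)pentadecan-2-yl acetate
Conditions: Ac2O, Sc(OTf)3 (1 mol%), MeCN, −20 °C
Reagents that add atoms: acetic anhydride, CC(=O)OC(C)=O
Why: Lewis-acid-catalysed acylation of a secondary alcohol, fast at low temperature and free of base, so neither the base-sensitive methoxyquinone nor the β-acyloxy arrangement (prone to elimination through the acidic C1' methylene) is endangered; the C2'–O bond is not broken, so the R configuration is retained.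

## Compound list

1 | (2R)-2-(chloromethyl)oxirane, (R)-epichlorohydrin | ClC[C@H]1CO1 | starting material
2 | dodecylmagnesium bromide | CCCCCCCCCCCC[Mg]Br | starting material
3 | (2R)-1-chloropentadecan-2-ol | CCCCCCCCCCCCC[C@H](CCl)O | intermediate
4 | (2R)-2-tridecyloxirane | CCCCCCCCCCCCC[C@@H]1CO1 | intermediate (not isolated)
5 | (4R)-heptadec-1-yn-4-ol | CCCCCCCCCCCCC[C@H](CC#C)O | intermediate
6 | tert-butyl[(4R)-heptadec-1-yn-4-yloxy]dimethylsilane | CCCCCCCCCCCCC[C@H](CC#C)O[Si](C)(C)C(C)(C)C | intermediate
7 | 9-[(1Z,4R)-2-bromo-4-(tert-butyldimethylsilyloxy)heptadec-1-en-1-yl]-9-borabicyclo[3.3.1]nonane | CCCCCCCCCCCCC[C@H](C/C(Br)=C/B1C2CCCC1CCC2)O[Si](C)(C)C(C)(C)C | intermediate (not isolated)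
8 | {[(4R)-2-bromoheptadec-1-en-4-yl]oxy}(tert-butyl)dimethylsilane | CCCCCCCCCCCCC[C@H](CC(Br)=C)O[Si](C)(C)C(C)(C)C | intermediate
9 | dimethyl squarate, 3,4-dimethoxycyclobut-3-ene-1,2-dione | COC1=C(OC)C(=O)C1=O | starting material
10 | 4-hydroxy-2,3-dimethoxycyclobut-2-en-1-one (racemic) | COC1=C(OC)C(O)C1=O | intermediate (not isolated)
11 | 3-methoxycyclobut-3-ene-1,2-dione | COC1=CC(=O)C1=O | intermediate
12 | [(4R)-4-(tert-butyldimethylsilyloxy)heptadec-1-en-2-yl]lithium | CCCCCCCCCCCCC[C@H](CC([Li])=C)O[Si](C)(C)C(C)(C)C | intermediate (not isolated)
13 | 4-[(4R)-4-(tert-butyldimethylsilyloxy)heptadec-1-en-2-yl]-4-hydroxy-3-methoxycyclobut-2-en-1-one (both epimers at ring C4) | CCCCCCCCCCCCC[C@H](CC(=C)C1(O)C(OC)=CC1=O)O[Si](C)(C)C(C)(C)C | intermediate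
14 | (3Z,7R)-7-(tert-butyldimethylsilyloxy)-4-hydroxy-3-methoxy-5-methylideneicosa-1,3-dien-1-one | CCCCCCCCCCCCC[C@H](CC(=C)/C(O)=C(OC)\C=C=O)O[Si](C)(C)C(C)(C)C | intermediate (not isolated)
15 | 5-[(2R)-2-(tert-butyldimethylsilyloxy)pentadecyl]-4-hydroxy-3-methoxycyclohexa-2,4-dien-1-one | CCCCCCCCCCCCC[C@H](CC1=C(O)C(OC)=CC(=O)C1)O[Si](C)(C)C(C)(C)C | intermediate (not isolated)
16 | 2-[(2R)-2-(tert-butyldimethylsilyloxy)pentadecyl]-6-methoxybenzene-1,4-diol | CCCCCCCCCCCCC[C@H](Cc1cc(O)cc(OC)c1O)O[Si](C)(C)C(C)(C)C | intermediate
17 | 2-[(2R)-2-(tert-butyldimethylsilyloxy)pentadecyl]-6-methoxycyclohexa-2,5-diene-1,4-dione | CCCCCCCCCCCCC[C@H](CC1=CC(=O)C=C(OC)C1=O)O[Si](C)(C)C(C)(C)C | intermediate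
18 | 2-[(2R)-2-hydroxypentadecyl]-6-methoxycyclohexa-2,5-diene-1,4-dione | CCCCCCCCCCCCC[C@H](CC1=CC(=O)C=C(OC)C1=O)O | intermediate
19 | (2R)-1-(5-methoxy-3,6-dioxocyclohexa-1,4-dien-1-yl)pentadecan-2-yl acetate | CCCCCCCCCCCCC[C@H](CC1=CC(=O)C=C(OC)C1=O)OC(C)=O | target

## Step count and risks

Total: 10 steps. Longest linear sequence: 9 steps (steps 1–4 and 6–10, from 1 to 19); step 5 is a one-step side branch.

**Step 7 (key step).** Part of the material may open with the hydroxyl turned inward, or the ketene may be captured by a hydroxyl group, its own or that of a second molecule, faster than it cyclises. Lactonisation or oligomerisation would then compete with ring expansion. Partial air oxidation of the product is harmless, since step 8 oxidises everything.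
Fallback: setting out from 13, the tertiary hydroxyl is capped (Me3SiCl, Et3N, CH2Cl2, 0 °C) to give 4-[(4R)-4-(tert-butyldimethylsilyloxy)heptadec-1-en-2-yl]-3-methoxy-4-(trimethylsilyloxy)cyclobut-2-en-1-one F1. With no free hydroxyl on the four-membered ring the ketene has only the electrocyclic channel, and the silyloxy donor still rotates outward. Thermolysis in toluene should then give, after enolisation, 5-[(2R)-2-(tert-butyldimethylsilyloxy)pentadecyl]-3-methoxy-4-(trimethylsilyloxy)phenol F2. Brief treatment with citric acid in methanol removes only the aryl trimethylsilyl ether, and the route is rejoined at 16.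

**Step 6.** The alkenyllithium may be lost before the C–C bond forms, by migration of silicon from oxygen to the carbanion (retro-Brook shift through a five-membered silicate) on any warming, or by proton transfer. Site selectivity on the small, very electrophilic dione may also erode.
Fallback: the union is run without the silyl group. Setting out from 8, Bu4NF in THF gives (4R)-2-bromoheptadec-1-en-4-ol F3. Deprotonation with n-BuLi (1 equiv) and exchange with t-BuLi (2 equiv) at −78 °C give lithium (4R)-2-lithioheptadec-1-en-4-olate F4, in which no silicon can migrate. Addition to 11 should give 4-hydroxy-4-[(4R)-4-hydroxyheptadec-1-en-2-yl]-3-methoxycyclobut-2-en-1-one F5. Thermolysis as in step 7 should give 2-[(2R)-2-hydroxypentadecyl]-6-methoxybenzene-1,4-diol F6, and Ag2O oxidation returns to the route at 18, which makes step 9 unnecessary.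

**Step 4.** The Lewis-acidic bromoborane may cleave the silyl ether, or the haloboration may be incompletely Markovnikov-selective.
Fallback: the halide is introduced through a vinylsilane. Setting out from 3, aqueous NaOH closes the epoxide 4, here isolated. Opening with the Grignard reagent prepared from (1-bromovinyl)trimethylsilane and magnesium (CuI cat., THF, −30 °C) gives (4R)-2-(trimethylsilyl)heptadec-1-en-4-ol F7. Silylation (TBSCl, imidazole) gives tert-butyldimethyl{[(4R)-2-(trimethylsilyl)heptadec-1-en-4-yl]oxy}silane F8. Ipso-iododesilylation with N-iodosuccinimide in MeCN/ClCH2CN gives tert-butyl{[(4R)-2-iodoheptadec-1-en-4-yl]oxy}dimethylsilane F9. Iodine–lithium exchange with t-BuLi delivers 12, where the route is rejoined within step 6.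

**Step 10.** The Lewis acid may promote addition of the anhydride to the quinone (Thiele–Winter acetoxylation), or cyclisation or elimination of the β-hydroxyalkyl quinone may compete with O-acetylation.
Fallback: the acylation is done at the hydroquinone oxidation level. Setting out from 18, reductive acetylation (Zn, Ac2O, NaOAc) gives (2R)-1-[2,5-bis(acetyloxy)-3-methoxyphenyl]pentadecan-2-yl acetate F10. NH4OAc in aqueous methanol cleaves the two aryl acetates and leaves the alkyl acetate, giving (2R)-1-(2,5-dihydroxy-3-methoxyphenyl)pentadecan-2-yl acetate F11. Ag2O oxidation returns to the route at 19.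

## Further compounds

F1 | step 7 | 4-[(4R)-4-(tert-butyldimethylsilyloxy)heptadec-1-en-2-yl]-3-methoxy-4-(trimethylsilyloxy)cyclobut-2-en-1-one | CCCCCCCCCCCCC[C@H](CC(=C)C1(O[Si](C)(C)C)C(OC)=CC1=O)O[Si](C)(C)C(C)(C)C
F2 | step 7 | 5-[(2R)-2-(tert-butyldimethylsilyloxy)pentadecyl]-3-methoxy-4-(trimethylsilyloxy)phenol | CCCCCCCCCCCCC[C@H](Cc1cc(O)cc(OC)c1O[Si](C)(C)C)O[Si](C)(C)C(C)(C)C
F3 | step 6 | (4R)-2-bromoheptadec-1-en-4-ol | CCCCCCCCCCCCC[C@H](CC(Br)=C)O
F4 | step 6 | lithium (4R)-2-lithioheptadec-1-en-4-olate | CCCCCCCCCCCCC[C@H](CC([Li])=C)O[Li]
F5 | step 6 | 4-hydroxy-4-[(4R)-4-hydroxyheptadec-1-en-2-yl]-3-methoxycyclobut-2-en-1-one | CCCCCCCCCCCCC[C@H](CC(=C)C1(O)C(OC)=CC1=O)O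
F6 | step 6 | 2-[(2R)-2-hydroxypentadecyl]-6-methoxybenzene-1,4-diol | CCCCCCCCCCCCC[C@H](Cc1cc(O)cc(OC)c1O)O
F7 | step 4 | (4R)-2-(trimethylsilyl)heptadec-1-en-4-ol | CCCCCCCCCCCCC[C@H](CC(=C)[Si](C)(C)C)O
F8 | step 4 | tert-butyldimethyl{[(4R)-2-(trimethylsilyl)heptadec-1-en-4-yl]oxy}silane | CCCCCCCCCCCCC[C@H](CC(=C)[Si](C)(C)C)O[Si](C)(C)C(C)(C)C
F9 | step 4 | tert-butyl{[(4R)-2-iodoheptadec-1-en-4-yl]oxy}dimethylsilane | CCCCCCCCCCCCC[C@H](CC(I)=C)O[Si](C)(C)C(C)(C)C
F10 | step 10 | (2R)-1-[2,5-bis(acetyloxy)-3-methoxyphenyl]pentadecan-2-yl acetate | CCCCCCCCCCCCC[C@H](Cc1cc(OC(C)=O)cc(OC)c1OC(C)=O)OC(C)=O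
F11 | step 10 | (2R)-1-(2,5-dihydroxy-3-methoxyphenyl)pentadecan-2-yl acetate | CCCCCCCCCCCCC[C@H](Cc1cc(O)cc(OC)c1O)OC(C)=O
A1 | alternative 1 | (2E)-4-(2-hydroxy-3,5-dimethoxyphenyl)but-2-en-1-yl methyl carbonate | COC(=O)OC/C=C/Cc1cc(OC)cc(OC)c1O
A2 | alternative 1 | (2S)-2-ethenyl-5,7-dimethoxy-2,3-dihydro-1-benzofuran | C=C[C@H](C1)Oc2c(OC)cc(OC)cc12
A3 | alternative 2 | 2-[2-(benzyloxy)-3-methoxyphenyl]-4,4,5,5-tetramethyl-1,3,2-dioxaborolane | COc1cccc(B2OC(C)(C)C(C)(C)O2)c1OCc1ccccc1
A4 | alternative 2 | tetradecyl N,N-di(propan-2-yl)carbamate | CCCCCCCCCCCCCCOC(=O)N(C(C)C)C(C)C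
A5 | alternative 2 | 2-{(2R)-1-[2-(benzyloxy)-3-methoxyphenyl]pentadecan-2-yl}-4,4,5,5-tetramethyl-1,3,2-dioxaborolane | CCCCCCCCCCCCC[C@H](Cc1cccc(OC)c1OCc1ccccc1)B1OC(C)(C)C(C)(C)O1
A6 | alternative 3 | 6-[(6R)-6-(tert-butyldimethylsilyloxy)-2,4-dioxononadecyl]-2,2-dimethyl-4H-1,3-dioxin-4-one | CCCCCCCCCCCCC[C@H](CC(=O)CC(=O)CC1=CC(=O)OC(C)(C)O1)O[Si](C)(C)C(C)(C)C
A7 | alternative 3 | methyl (9R)-9-(tert-butyldimethylsilyloxy)-3,5,7-trioxodocosanoate | CCCCCCCCCCCCC[C@H](CC(=O)CC(=O)CC(=O)CC(=O)OC)O[Si](C)(C)C(C)(C)C
A8 | alternative 3 | methyl 2,4-dihydroxy-6-[(2R)-2-(tert-butyldimethylsilyloxy)pentadecyl]benzoate | CCCCCCCCCCCCC[C@H](Cc1cc(O)cc(O)c1C(=O)OC)O[Si](C)(C)C(C)(C)C
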